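**Strategy.** The plan rests on cutting the C3=C4 double bond of the pyran ring. Ring-closing metathesis joins a vinyl group on aromatic C4a to a vinyl group on the fully substituted ether carbon C2, both held in place by the O1–C8a linkage, and closes the 2H-chromene in one operation; the hindered exocyclic C2'=CH2 of the cyclohexane is a spectator. The diene precursor is a tertiary allyl aryl ether whose C2 is set by catalyst-controlled O-allylation. C1' and C3' are set beforehand in a temporary decalin: an auxiliary fixes C1', thermodynamic epimerisation relays it to C3', and a fragmentation removes the extra ring.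

Key step: step 12

Numbering used: chromene O1, C2, C3, C4, C4a, C5–C8, C8a; cyclohexane C1' (quaternary), C2' (methylidene-bearing), C3' (CHMe). The target is (2S,1'R,3'R) with the C1' and C3' methyl groups trans.

The ligand enantiomer meant is the one that gives the (S)-ether from the E-carbonate in step 10; the sense is checked in the first run.

**Step 1**
Reactants: 1 2,6-dimethylcyclohexan-1-one (commercial cis/trans mixture); 2 (S)-1-phenylethan-1-amine; 3 but-3-en-2-one
Product: 6 (2R)-2,6-dimethyl-2-(3-oxobutyl)cyclohexan-1-one (both C6 epimers), via ketimine 4 (not isolated), via adduct imine 5 (not isolated)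
Conditions: 2, TsOH (cat.), toluene, Dean–Stark, reflux; concentrate; 3, THF, 25 °C; 20% aq AcOH, 25 °C
Reagents that add atoms: water, O
Why: Asymmetric Michael addition of a chiral imine, in which the more substituted secondary enamine tautomer of 4 adds to the enone through a compact aza-ene-type transition state on the face away from the phenyl group of the auxiliary, so the quaternary centre should form as (R), while C6 stays a mixture that step 2 corrects.

**Step 2**
Reactants: 6 (2R)-2,6-dimethyl-2-(3-oxobutyl)cyclohexan-1-one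
Product: 7 (4aR,8R)-4a,8-dimethyl-4,4a,5,6,7,8-hexahydronaphthalen-2(3H)-one
Conditions: NaOMe, MeOH, 60 °C
Reagents that add atoms: none
Why: Intramolecular aldol condensation (second stage of a Robinson annulation) under equilibrating base, in which C8, now the γ-carbon of the enone, epimerises through the dienolate to the equatorial methyl epimer trans to the angular methyl group (no 1,3-diaxial Me/Me contact), so C4a is relayed to C8 by thermodynamic control.

**Step 3**
Reactants: 7 (4aR,8R)-4a,8-dimethyl-4,4a,5,6,7,8-hexahydronaphthalen-2(3H)-one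
Product: 8 (4aR,8R)-1,8a-epoxy-4a,8-dimethyloctahydronaphthalen-2(1H)-one (epoxide face not controlled)
Conditions: 30% H2O2, aq NaOH, MeOH, 0 → 25 °C
Reagents that add atoms: hydrogen peroxide, OO
Why: Weitz–Scheffer nucleophilic epoxidation of the enone, whose facial outcome does not matter because C1 and C8a lose their configuration in step 4.

**Step 4**
Reactants: 8 (4aR,8R)-1,8a-epoxy-4a,8-dimethyloctahydronaphthalen-2(1H)-one
Product: 10 (2R,6R)-2-(but-3-yn-1-yl)-2,6-dimethylcyclohexan-1-one, via tosylhydrazone 9 (not isolated)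
Conditions: TsNHNH2, AcOH/CH2Cl2 1:1, −20 → 25 °C
Reagents that add atoms: none
Why: Eschenmoser–Tanabe fragmentation, in which the tosylhydrazone opens the epoxide to a β-alkoxy azoalkene that fragments with loss of N2 and sulfinate, cleaving C1–C8a to a ring ketone and a terminal alkyne and so excising the temporary ring, while the weakly acidic medium should not enolise the new α-methyl ketone centre.

**Step 5**
Reactants: 10 (2R,6R)-2-(but-3-yn-1-yl)-2,6-dimethylcyclohexan-1-one
Product: 11 (1R,3R)-1-(but-3-yn-1-yl)-1,3-dimethyl-2-methylidenecyclohexane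
Conditions: Zn, CH2Br2, TiCl4, THF/CH2Cl2, 0 → 25 °C
Reagents that add atoms: dibromomethane, BrCBr
Why: Takai–Lombardo methylenation, whose non-basic zinc/titanium methylene reagent converts hindered enolisable ketones into alkenes without epimerising the adjacent C–H stereocentre and leaves the alkyne alone.

**Step 6**
Reactants: 11 (1R,3R)-1-(but-3-yn-1-yl)-1,3-dimethyl-2-methylidenecyclohexane
Product: 14 (2E)-5-[(1R,3R)-1,3-dimethyl-2-methylidenecyclohexyl]-3-methylpent-2-en-1-ol, via alkenylalane 12 (not isolated), via lithium alanate 13 (not isolated)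
Conditions: Me3Al, Cp2ZrCl2 (cat.), CH2Cl2, 0 → 25 °C; n-BuLi, THF, −78 °C; (CH2O)n, −78 → 25 °C
Reagents that add atoms: trimethylaluminium, C[Al](C)C; formaldehyde (as paraformaldehyde), C=O
Why: Negishi zirconium-catalysed carboalumination, a syn addition of Me–Al across the terminal alkyne with methyl on the internal carbon, followed by formaldehyde trapping of the alanate with retention, which should give only the E allylic alcohol, the neopentyl-flanked 1,1-disubstituted alkene being too hindered to carbometalate.

**Step 7**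
Reactants: 14 (2E)-5-[(1R,3R)-1,3-dimethyl-2-methylidenecyclohexyl]-3-methylpent-2-en-1-ol
Product: 15 (2E)-5-[(1R,3R)-1,3-dimethyl-2-methylidenecyclohexyl]-3-methylpent-2-en-1-yl methyl carbonate
Conditions: ClCO2Me, pyridine, CH2Cl2, 0 °C
Reagents that add atoms: methyl chloroformate, COC(Cl)=O
Why: Routine acylation of a primary allylic alcohol, giving the carbonate leaving group needed for the allylic substitution.

**Step 8**
Reactants: 16 1,2,4-trimethoxybenzene
Product: 18 2,3,6-trimethoxybenzaldehyde, via aryllithium 17 (not isolated)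
Conditions: n-BuLi, TMEDA, THF, 0 °C; DMF, 0 → 25 °C; aq NH4Cl
Reagents that add atoms: N,N-dimethylformamide, CN(C)C=O
Why: Directed ortho-metalation at C3, the only position flanked by two methoxy groups, followed by formylation of the aryllithium.

**Step 9**
Reactants: 18 2,3,6-trimethoxybenzaldehyde
Product: 19 2,6-dihydroxy-3-methoxybenzaldehyde
Conditions: BCl3 (3 equiv), CH2Cl2, −78 → 25 °C; H2O
Reagents that add atoms: none
Why: Chelation-directed ether cleavage, in which boron bound to the formyl oxygen delivers chloride only to the two O-methyl groups ortho to the carbonyl, so the C3 methoxy group, which lacks this assistance, should survive.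

**Step 10**
Reactants: 15 (2E)-5-[(1R,3R)-1,3-dimethyl-2-methylidenecyclohexyl]-3-methylpent-2-en-1-yl methyl carbonate; 19 2,6-dihydroxy-3-methoxybenzaldehyde
Product: 20 2-hydroxy-3-methoxy-6-{[(3S)-5-[(1R,3R)-1,3-dimethyl-2-methylidenecyclohexyl]-3-methylpent-1-en-3-yl]oxy}benzaldehyde
Conditions: Pd2(dba)3·CHCl3 (2 mol%), trans-N,N'-bis[2-(diphenylphosphino)benzoyl]cyclohexane-1,2-diamine (6 mol%, single enantiomer chosen for the (S)-ether), CH2Cl2, 25 °C
Reagents that add atoms: none
Why: Tsuji–Trost asymmetric allylic etherification, in which zerovalent palladium ionises the carbonate and the phenoxide attacks the more substituted terminus of the π-allyl complex inside the chiral pocket of the ligand, giving the branched tertiary ether and setting its stereocentre (the future C2) as (S) by catalyst control, with the hydroxyl that has one ortho substituent reacting in preference to the one wedged between formyl and methoxy groups.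

**Step 11**
Reactants: 20 2-hydroxy-3-methoxy-6-{[(3S)-5-[(1R,3R)-1,3-dimethyl-2-methylidenecyclohexyl]-3-methylpent-1-en-3-yl]oxy}benzaldehyde
Product: 21 2-ethenyl-6-methoxy-3-{[(3S)-5-[(1R,3R)-1,3-dimethyl-2-methylidenecyclohexyl]-3-methylpent-1-en-3-yl]oxy}phenol
Conditions: Ph3PCH3Br, KOtBu (3 equiv each), THF, 0 → 25 °C
Reagents that add atoms: methyltriphenylphosphonium bromide, C[P+](c1ccccc1)(c1ccccc1)c1ccccc1.[Br-]
Why: Wittig methylenation of the aryl aldehyde, in which excess ylide absorbs the phenolic proton and the tertiary allyl aryl ether is inert to the ylide.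

**Step 12**
Reactants: 21 2-ethenyl-6-methoxy-3-{[(3S)-5-[(1R,3R)-1,3-dimethyl-2-methylidenecyclohexyl]-3-methylpent-1-en-3-yl]oxy}phenol
Product: 22 (2S)-2-{2-[(1R,3R)-1,3-dimethyl-2-methylidenecyclohexyl]ethyl}-6-methoxy-2-methyl-2H-chromen-5-ol
Conditions: second-generation Grubbs catalyst (H2IMes)(PCy3)Cl2Ru=CHPh (5 mol%), CH2Cl2 (5 mM), 40 °C
Reagents that add atoms: none
Why: Ring-closing olefin metathesis: the ruthenium alkylidene first exchanges onto the unhindered styrenyl vinyl group on C4a (the ortho ether oxygen can chelate the metal), then undergoes intramolecular [2+2] cycloaddition with the vinyl group on C2 and cycloreversion, releasing ethene and forming the C3=C4 bond. The closest known reaction type is the ring-closing metathesis of 2-vinylaryl allyl ethers to 2H-chromenes. The pyran ring closes as a six-membered ring from a 1,7-diene, with both alkene carbons inside the new ring and the cis geometry imposed by the ring. No stereocentre is created; C2 (set in step 10), C1' and C3' are spectators, and the neutral conditions should not ionise the tertiary allylic aryl ether. The step needs chemoselectivity for the two monosubstituted alkenes over the exocyclic C2'=CH2, which is secured because that 1,1-disubstituted alkene is flanked by the quaternary C1' and the tertiary C3'; high dilution suppresses cross-metathesis and the free phenol is tolerated.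

**Step 13**
Reactants: 22 (2S)-2-{2-[(1R,3R)-1,3-dimethyl-2-methylidenecyclohexyl]ethyl}-6-methoxy-2-methyl-2H-chromen-5-ol
Product: 23 (2S)-2-{2-[(1R,3R)-1,3-dimethyl-2-methylidenecyclohexyl]ethyl}-6-methoxy-2-methyl-2H-chromene-5,8-dione
Conditions: (KSO3)2NO, aq KH2PO4, acetone/H2O, 0 → 25 °C
Reagents that add atoms: potassium nitrosodisulfonate (Fremy's salt), [K+].[K+].[O]N(S(=O)(=O)[O-])S(=O)(=O)[O-]
Why: Teuber oxidation, in which the nitrosodisulfonate radical oxidises a phenol with a free para position to the para-quinone, here introducing the C8 oxygen without touching the alkenes.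

**Step 14**
Reactants: 23 (2S)-2-{2-[(1R,3R)-1,3-dimethyl-2-methylidenecyclohexyl]ethyl}-6-methoxy-2-methyl-2H-chromene-5,8-dione
Product: 24 (2S)-2-{2-[(1R,3R)-1,3-dimethyl-2-methylidenecyclohexyl]ethyl}-6-methoxy-2-methyl-2H-chromene-5,8-diol
Conditions: Na2S2O4, EtOAc/H2O, 25 °C, under Ar
Reagents that add atoms: none
Why: Two-electron reduction of the quinone to the hydroquinone by dithionite, which affects no stereocentre and no alkene.

**Compound list**

1 | 2,6-dimethylcyclohexan-1-one (cis/trans mixture) | CC1CCCC(C)C1=O | starting material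
2 | (S)-1-phenylethan-1-amine | C[C@H](N)c1ccccc1 | starting material
3 | but-3-en-2-one (methyl vinyl ketone) | C=CC(C)=O | starting material
4 | (1S)-N-(2,6-dimethylcyclohexylidene)-1-phenylethan-1-amine | CC1CCCC(C)C1=N[C@@H](C)c1ccccc1 | intermediate (not isolated)
5 | 4-[(1R)-1,3-dimethyl-2-{[(1S)-1-phenylethyl]imino}cyclohexyl]butan-2-one | CC(=O)CC[C@@]1(C)CCCC(C)C1=N[C@@H](C)c1ccccc1 | intermediate (not isolated)
6 | (2R)-2,6-dimethyl-2-(3-oxobutyl)cyclohexan-1-one (C6 epimers) | O=C1C(C)CCC[C@]1(C)CCC(C)=O | intermediate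
7 | (4aR,8R)-4a,8-dimethyl-4,4a,5,6,7,8-hexahydronaphthalen-2(3H)-one | O=C1C=C2[C@H](C)CCC[C@]2(C)CC1 | intermediate
8 | (4aR,8R)-1,8a-epoxy-4a,8-dimethyloctahydronaphthalen-2(1H)-one (epoxide face not controlled) | O=C1CC[C@@]2(C)CCC[C@@H](C)C23OC13 | intermediate
9 | N'-[(4aR,8R)-1,8a-epoxy-4a,8-dimethyloctahydronaphthalen-2(1H)-ylidene]-4-methylbenzenesulfonohydrazide | Cc1ccc(cc1)S(=O)(=O)NN=C1CC[C@@]2(C)CCC[C@@H](C)C23OC13 | intermediate (not isolated)
10 | (2R,6R)-2-(but-3-yn-1-yl)-2,6-dimethylcyclohexan-1-one | O=C1[C@H](C)CCC[C@]1(C)CCC#C | intermediate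
11 | (1R,3R)-1-(but-3-yn-1-yl)-1,3-dimethyl-2-methylidenecyclohexane | C=C1[C@H](C)CCC[C@]1(C)CCC#C | intermediate
12 | {(1E)-4-[(1R,3R)-1,3-dimethyl-2-methylidenecyclohexyl]-2-methylbut-1-en-1-yl}dimethylalumane | C=C1[C@H](C)CCC[C@]1(C)CC/C(C)=C/[Al](C)C | intermediate (not isolated)
13 | lithium butyl{(1E)-4-[(1R,3R)-1,3-dimethyl-2-methylidenecyclohexyl]-2-methylbut-1-en-1-yl}dimethylaluminate | [Li+].C=C1[C@H](C)CCC[C@]1(C)CC/C(C)=C/[Al-](C)(C)CCCC | intermediate (not isolated)
14 | (2E)-5-[(1R,3R)-1,3-dimethyl-2-methylidenecyclohexyl]-3-methylpent-2-en-1-ol | C=C1[C@H](C)CCC[C@]1(C)CC/C(C)=C/CO | intermediate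
15 | (2E)-5-[(1R,3R)-1,3-dimethyl-2-methylidenecyclohexyl]-3-methylpent-2-en-1-yl methyl carbonate | C=C1[C@H](C)CCC[C@]1(C)CC/C(C)=C/COC(=O)OC | intermediate
16 | 1,2,4-trimethoxybenzene | COc1ccc(OC)c(OC)c1 | starting material
17 | (2,3,6-trimethoxyphenyl)lithium | COc1ccc(OC)c([Li])c1OC | intermediate (not isolated)
18 | 2,3,6-trimethoxybenzaldehyde | COc1ccc(OC)c(C=O)c1OC | intermediate
19 | 2,6-dihydroxy-3-methoxybenzaldehyde | COc1ccc(O)c(C=O)c1O | intermediate
20 | 2-hydroxy-3-methoxy-6-{[(3S)-5-[(1R,3R)-1,3-dimethyl-2-methylidenecyclohexyl]-3-methylpent-1-en-3-yl]oxy}benzaldehyde | C=C1[C@H](C)CCC[C@]1(C)CC[C@@](C)(C=C)Oc1ccc(OC)c(O)c1C=O | intermediate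
21 | 2-ethenyl-6-methoxy-3-{[(3S)-5-[(1R,3R)-1,3-dimethyl-2-methylidenecyclohexyl]-3-methylpent-1-en-3-yl]oxy}phenol | C=C1[C@H](C)CCC[C@]1(C)CC[C@@](C)(C=C)Oc1ccc(OC)c(O)c1C=C | intermediate
22 | (2S)-2-{2-[(1R,3R)-1,3-dimethyl-2-methylidenecyclohexyl]ethyl}-6-methoxy-2-methyl-2H-chromen-5-ol | C=C1[C@H](C)CCC[C@]1(C)CC[C@@]1(C)C=Cc2c(O)c(OC)ccc2O1 | intermediate
23 | (2S)-2-{2-[(1R,3R)-1,3-dimethyl-2-methylidenecyclohexyl]ethyl}-6-methoxy-2-methyl-2H-chromene-5,8-dione | C=C1[C@H](C)CCC[C@]1(C)CC[C@@]1(C)C=CC2=C(O1)C(=O)C=C(OC)C2=O | intermediate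
24 | (2S)-2-{2-[(1R,3R)-1,3-dimethyl-2-methylidenecyclohexyl]ethyl}-6-methoxy-2-methyl-2H-chromene-5,8-diol | C=C1[C@H](C)CCC[C@]1(C)CC[C@@]1(C)C=Cc2c(O)c(OC)cc(O)c2O1 | target

**Step count and risks**

Total: 14 steps. Longest linear sequence: 12 steps (steps 1–7, then 10–14); the arene branch (steps 8 and 9) joins at step 10.

The three steps most likely to fail:

Step 10 (allylic etherification). What may go wrong: attack of the phenoxide at the unsubstituted allyl terminus, loss of facial control if the syn and anti π-allyl complexes do not equilibrate fast enough, alkylation at the more hindered hydroxyl, or re-ionisation of the tertiary ether by zerovalent palladium. The fallback sets out from 14 and comes back at 20; it makes the C–O stereocentre by epoxidation instead of allylic substitution. Sharpless epoxidation of 14 (Ti(OiPr)4, L-(+)-diethyl tartrate, t-BuOOH, 4 Å sieves, CH2Cl2, −20 °C) should give the (2S,3S)-epoxy alcohol F1. I2, PPh3 and imidazole convert it into the epoxy iodide F2, and zinc dust in AcOH/MeOH opens this reductively to the (3S)-tertiary allylic alcohol F3 without touching the tertiary C–O bond. In parallel, 5-fluoro-2-methoxyphenol is ortho-formylated (MgCl2, Et3N, paraformaldehyde, MeCN) to the fluorosalicylaldehyde F4, which is silylated (iPr3SiCl, imidazole) to the silyl ether F5. The potassium alkoxide of F3 (KN(SiMe3)2, THF/DMF) displaces the fluoride of F5, which is ortho to the formyl group, by nucleophilic aromatic substitution to give the aryl ether F6. Bu4NF then removes the silyl group to give 20.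

Step 5 (methylenation). What may go wrong: the carbonyl group lies between a quaternary and a tertiary carbon, so addition of the methylene reagent may be too slow, and enolisation may scramble C6. The fallback sets out from 10 and comes back at 11; it is a Peterson olefination. Me3SiCH2Li with CeCl3 (THF, −78 °C, one further equivalent for the alkyne proton) adds to the ketone without enolisation to give the β-hydroxysilane F7, and KH in THF eliminates it to 11.

Step 4 (fragmentation). What may go wrong: slow hydrazone formation next to the epoxide, premature epoxide opening by acetic acid, or diversion of the diazene intermediate to reduction products, so that little alkynone forms. The fallback sets out from 7 and comes back at 11; it uses oxidative cleavage in place of fragmentation. Ozonolysis of the enone 7 (O3, EtOAc/AcOH; then H2O2) cuts C1=C8a and C1–C2 and should give the keto acid F8, with C1 lost as formic acid. Methylenation as in step 5 gives the acid F9, LiAlH4 reduces it to the alcohol F10, Dess–Martin periodinane gives the aldehyde F11, and the Ohira–Bestmann reagent (dimethyl (1-diazo-2-oxopropyl)phosphonate, K2CO3, MeOH) homologates it to the alkyne 11.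

**Further compounds**

F1 | step 10 | {(2S,3S)-3-{2-[(1R,3R)-1,3-dimethyl-2-methylidenecyclohexyl]ethyl}-3-methyloxiran-2-yl}methanol | C=C1[C@H](C)CCC[C@]1(C)CC[C@]1(C)O[C@H]1CO
F2 | step 10 | (2R,3S)-3-{2-[(1R,3R)-1,3-dimethyl-2-methylidenecyclohexyl]ethyl}-2-(iodomethyl)-3-methyloxirane | C=C1[C@H](C)CCC[C@]1(C)CC[C@]1(C)O[C@H]1CI
F3 | step 10 | (3S)-5-[(1R,3R)-1,3-dimethyl-2-methylidenecyclohexyl]-3-methylpent-1-en-3-ol | C=C1[C@H](C)CCC[C@]1(C)CC[C@@](C)(C=C)O
F4 | step 10 | 6-fluoro-2-hydroxy-3-methoxybenzaldehyde | COc1ccc(F)c(C=O)c1O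
F5 | step 10 | 6-fluoro-3-methoxy-2-{[tri(propan-2-yl)silyl]oxy}benzaldehyde | COc1ccc(F)c(C=O)c1O[Si](C(C)C)(C(C)C)C(C)C
F6 | step 10 | 3-methoxy-6-{[(3S)-5-[(1R,3R)-1,3-dimethyl-2-methylidenecyclohexyl]-3-methylpent-1-en-3-yl]oxy}-2-{[tri(propan-2-yl)silyl]oxy}benzaldehyde | C=C1[C@H](C)CCC[C@]1(C)CC[C@@](C)(C=C)Oc1ccc(OC)c(O[Si](C(C)C)(C(C)C)C(C)C)c1C=O
F7 | step 5 | (2R,6R)-2-(but-3-yn-1-yl)-2,6-dimethyl-1-[(trimethylsilyl)methyl]cyclohexan-1-ol (carbinol centre not controlled) | C[Si](C)(C)CC1(O)[C@H](C)CCC[C@]1(C)CCC#C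
F8 | step 4 | 3-[(1R,3R)-1,3-dimethyl-2-oxocyclohexyl]propanoic acid | O=C1[C@H](C)CCC[C@]1(C)CCC(O)=O
F9 | step 4 | 3-[(1R,3R)-1,3-dimethyl-2-methylidenecyclohexyl]propanoic acid | C=C1[C@H](C)CCC[C@]1(C)CCC(O)=O
F10 | step 4 | 3-[(1R,3R)-1,3-dimethyl-2-methylidenecyclohexyl]propan-1-ol | C=C1[C@H](C)CCC[C@]1(C)CCCO
F11 | step 4 | 3-[(1R,3R)-1,3-dimethyl-2-methylidenecyclohexyl]propanal | C=C1[C@H](C)CCC[C@]1(C)CCC=O
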